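**Retrosynthetic overview**
1. Feature: ring B carries B1 O–ring A, B2 CH3, B3 OCH3, B4 H, B5 i-Pr and B6 O–ring C. The B3 methoxy group lies para to the B6 oxygen, with H and then i-Pr between them. An alkenyl(methoxy)carbene, a terminal alkyne and CO leave exactly this pattern.
2. Last bond: B6–O–C3 of quinone ring C is cut to the B6 phenol and 3-bromo-5-isopropyl-2-methyl-1,4-benzoquinone (addition–elimination).
3. Key cut: ring B is split into (CO)5Cr=C(OMe)–C(CH3)=CH–O–ring A (B3, B2, B1), 3-methylbut-1-yne (B4, B5) and one CO ligand (B6). The bonds formed are B3–B4, B5–B6 and B6–B1.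
4. The crowded A–O–B1 oxygen is placed earlier by O-allylation of 4-methoxythymol. The sequence is allyl → Z-propenyl → Z-2-bromopropenyl → vinyllithium → Cr(CO)6/MeOTf.
5. Ring order: rings A and C come ready-made from thymol through the shared intermediate 4-methoxythymol. Ring B is the only ring built.

Key step: step 7

Assumption: the SMILES holds no stereocentre and the diaryl ether axes are taken as freely rotating. The target is therefore treated as achiral, and only alkene geometry in intermediates needs control.

Step 1
Reactants: 1 thymol
Product: 2 4-bromothymol (4-bromo-5-methyl-2-isopropylphenol)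
Conditions: NBS (1.0 equiv), MeCN, 0 °C → rt
Reagents that add atoms: N-bromosuccinimide, O=C1CCC(=O)N1Br
Why: Electrophilic aromatic bromination, in which the hydroxyl group directs to the open para position C4 and the only free ortho site C6 reacts more slowly with NBS in a polar solvent.

Step 2
Reactants: 2 4-bromothymol
Product: 3 4-methoxythymol (4-methoxy-5-methyl-2-isopropylphenol)
Conditions: NaOMe (5 equiv), CuBr (10 mol %), MeOH–DMF, 110 °C; then aq. HCl
Reagents that add atoms: sodium methoxide, C[O-].[Na+]
Why: Ullmann-type copper-catalysed methoxylation of an aryl bromide, which tolerates the deprotonated phenol as in the technical conversion of 4-bromo-2-tert-butylphenol into the corresponding 4-methoxyphenol.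

Step 3
Reactants: 3 4-methoxythymol; 4 allyl bromide
Product: 5 allyl 4-methoxythymyl ether (1-allyloxy-4-methoxy-5-methyl-2-isopropylbenzene)
Conditions: K2CO3, acetone, reflux
Reagents that add atoms: allyl bromide, C=CCBr
Why: Williamson ether synthesis, which makes the bond from the ring A oxygen to the future B1 carbon by SN2 on an unhindered allylic bromide, so the isopropyl group beside the oxygen does not interfere.

Step 4
Reactants: 5 allyl 4-methoxythymyl ether
Product: 6 (Z)-prop-1-enyl 4-methoxythymyl ether
Conditions: t-BuOK (0.3 equiv), DMSO, rt
Reagents that add atoms: none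
Why: Base-catalysed allyl to propenyl ether isomerisation, which under kinetic control passes through the cisoid oxyallyl anion and should therefore give mainly the Z enol ether, far below the temperature of a Claisen rearrangement.

Step 5
Reactants: 6 (Z)-prop-1-enyl 4-methoxythymyl ether
Product: 8 (Z)-2-bromoprop-1-enyl 4-methoxythymyl ether (Br cis to the aryloxy group), via 1,2-dibromopropyl ether 7 (not isolated)
Conditions: Br2 (1.0 equiv), CH2Cl2, −78 °C; then DBU (2 equiv), −78 °C → rt
Reagents that add atoms: bromine, BrBr
Why: Bromination–dehydrobromination of an enol ether as used for 2-bromoglycals, in which the enol ether takes up bromine at −78 °C much faster than ring A, and anti addition followed by anti E2 loss of the C2 hydrogen with the labile C1 bromide should place Br cis to the aryloxy group.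

Step 6
Reactants: 8 (Z)-2-bromoprop-1-enyl 4-methoxythymyl ether; 9 chromium hexacarbonyl
Product: 12 pentacarbonyl[(2Z)-1-methoxy-3-(4-methoxy-5-methyl-2-isopropylphenoxy)-2-methylprop-2-enylidene]chromium(0), via vinyllithium 10 (not isolated), via lithium acylchromate 11 (not isolated)
Conditions: t-BuLi (2.0 equiv), Et2O, −90 °C; cannula into Cr(CO)6, THF, −78 → 0 °C; then MeOTf, CH2Cl2, 0 °C → rt
Reagents that add atoms: chromium hexacarbonyl, O=C=[Cr](=C=O)(=C=O)(=C=O)(=C=O)=C=O; methyl triflate, COS(=O)(=O)C(F)(F)F
Why: Fischer carbene synthesis, in which bromine–lithium exchange with retention gives a vinyllithium whose lithium lies cis to the ether oxygen (internally coordinated and left with only a slow syn β-elimination, as in cis-2-alkoxyvinyllithiums), this adds to a carbonyl ligand of 9, and the hard electrophile methyl triflate alkylates the acylate oxygen.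

Step 7
Reactants: 12 the (Z)-β-aryloxyalkenyl methoxycarbene complex; 13 3-methylbut-1-yne
Product: 15 2-(4-methoxy-5-methyl-2-isopropylphenoxy)-4-methoxy-3-methyl-6-isopropylphenol (ring A–O–ring B phenol), via tricarbonylchromium complex 14 (not isolated)
Conditions: 13 (3 equiv), degassed THF (0.05 M), 50 °C, sealed tube; then air, Et2O, daylight, rt
Reagents that add atoms: 3-methylbut-1-yne, CC(C)C#C
Why: Dötz benzannulation: loss of one cis CO from 12 lets 13 bind and insert into the Cr=C bond (B3–B4), a CO ligand migrates onto the new carbene carbon (B5–B6) to give a chromium-bound dienylketene, and ring B closes by a six-electron electrocyclisation of the ketene carbon onto the aryloxy-bearing alkene carbon (B6–B1). The cyclohexa-2,4-dienone so formed holds H and OAr on its single sp3 carbon, so it can only aromatise by shifting that hydrogen to oxygen, which leaves the B6 phenol free and the B3 methoxy group in place; the arene stays on Cr(CO)3 as 14 until air removes the metal, and stronger oxidants are avoided because they would carry the 4-methoxyphenol on to a quinone. The closest known reaction type is the benzannulation of α-substituted alkenyl(methoxy)carbene chromium complexes with terminal alkynes, the substrate class that gives phenols most dependably; oxygen on the β-carbon has a parallel in 3-furyl carbene complexes and a group cis to the carbene carbon is tolerated because β,β-disubstituted alkenyl complexes still close, but an acyclic β-aryloxy group is an extension whose behaviour has to be tested. The regiochemistry needed (isopropyl at B5, hydrogen at B4) is secured by the size difference in 13, since the larger alkyne substituent ends up next to the CO-derived carbon and away from the methoxy-bearing one. The chemoselectivity needed is CO insertion rather than five-membered ring closure, the path taken by β-amino analogues; here the donor is a hindered aryloxy oxygen that shares its lone pair with ring A, and THF at moderate temperature favours the phenol channel. No stereocentre is formed and the Z geometry of 12, needed only for making it, disappears in the aromatic ring.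

Step 8
Reactants: 3 4-methoxythymol
Product: 16 6-bromo-4-methoxythymol (2-bromo-4-methoxy-3-methyl-6-isopropylphenol)
Conditions: NBS (1.0 equiv), i-Pr2NH (10 mol %), dry CH2Cl2, 0 °C
Reagents that add atoms: N-bromosuccinimide, O=C1CCC(=O)N1Br
Why: Electrophilic bromination ortho to the free hydroxyl group, where C6 is activated by the stronger donor and flanked only by methyl while C3 is ortho to the weaker methoxy donor and shielded by isopropyl, and exclusion of water keeps oxidation to the quinone from competing.

Step 9
Reactants: 16 6-bromo-4-methoxythymol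
Product: 17 3-bromo-5-isopropyl-2-methyl-1,4-benzoquinone (6-bromothymoquinone)
Conditions: PhI(OAc)2 (1.1 equiv), MeCN–H2O (2:1), 0 °C
Reagents that add atoms: water, O
Why: Hypervalent-iodine oxidation of a 4-methoxyphenol, in which water captures the oxidised ring at the methoxy-bearing carbon and the hemiketal loses methanol, so the p-quinone should form with the bromine untouched.

Step 10
Reactants: 15 ring A–O–ring B phenol; 17 3-bromo-5-isopropyl-2-methyl-1,4-benzoquinone
Product: 19 CNP0335608.0 (3-[2-(4-methoxy-5-methyl-2-isopropylphenoxy)-4-methoxy-3-methyl-6-isopropylphenoxy]-5-isopropyl-2-methyl-1,4-benzoquinone), via caesium phenoxide 18 (not isolated)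
Conditions: Cs2CO3 (1.2 equiv), MeCN, Ar, dark, 0 °C → rt
Reagents that add atoms: none
Why: Addition–elimination on a haloquinone, in which the phenoxide adds to the bromine-bearing carbon perpendicular to the ring plane so that the flanking groups interfere little, and irreversible loss of bromide restores the quinone, as in known preparations of aryloxyquinones from bromo- or chloroquinones and phenols.

**Compound list**
1 | thymol | Cc1ccc(C(C)C)c(O)c1 | starting material
2 | 4-bromothymol | Cc1cc(O)c(C(C)C)cc1Br | intermediate
3 | 4-methoxythymol | COc1cc(C(C)C)c(O)cc1C | intermediate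
4 | allyl bromide | C=CCBr | starting material
5 | allyl 4-methoxythymyl ether | C=CCOc1cc(C)c(OC)cc1C(C)C | intermediate
6 | (Z)-prop-1-enyl 4-methoxythymyl ether | C/C=C\Oc1cc(C)c(OC)cc1C(C)C | intermediate
7 | 1,2-dibromopropyl 4-methoxythymyl ether (racemic, diastereomers interconvert at the α-bromo ether carbon) | CC(Br)C(Br)Oc1cc(C)c(OC)cc1C(C)C | intermediate (not isolated)
8 | (Z)-2-bromoprop-1-enyl 4-methoxythymyl ether | Br/C(C)=C\Oc1cc(C)c(OC)cc1C(C)C | intermediate
9 | chromium hexacarbonyl | O=C=[Cr](=C=O)(=C=O)(=C=O)(=C=O)=C=O | starting material
10 | 1-(4-methoxythymyloxy)prop-1-en-2-yllithium, Li cis to O (formal descriptor E because CH3 outranks Li) | [Li]/C(C)=C\Oc1cc(C)c(OC)cc1C(C)C | intermediate (not isolated)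
11 | lithium pentacarbonyl[(Z)-3-aryloxy-2-methylacryloyl]chromate | [Li+].[O-]C(/C(C)=C\Oc1cc(C)c(OC)cc1C(C)C)=[Cr](=C=O)(=C=O)(=C=O)(=C=O)=C=O | intermediate (not isolated)
12 | pentacarbonyl[(2Z)-1-methoxy-3-(4-methoxy-5-methyl-2-isopropylphenoxy)-2-methylprop-2-enylidene]chromium(0) | COC(/C(C)=C\Oc1cc(C)c(OC)cc1C(C)C)=[Cr](=C=O)(=C=O)(=C=O)(=C=O)=C=O | intermediate
13 | 3-methylbut-1-yne | CC(C)C#C | starting material
14 | tricarbonyl(η6-ring B)chromium complex of 15 (η6 bond written as a dot) | COc1cc(C(C)C)c(Oc2c(C)c(OC)cc(C(C)C)c2O)cc1C.O=C=[Cr](=C=O)=C=O | intermediate (not isolated)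
15 | 2-(4-methoxy-5-methyl-2-isopropylphenoxy)-4-methoxy-3-methyl-6-isopropylphenol | COc1cc(C(C)C)c(Oc2c(C)c(OC)cc(C(C)C)c2O)cc1C | intermediate
16 | 6-bromo-4-methoxythymol | COc1cc(C(C)C)c(O)c(Br)c1C | intermediate
17 | 3-bromo-5-isopropyl-2-methyl-1,4-benzoquinone | CC1=C(Br)C(=O)C(C(C)C)=CC1=O | intermediate
18 | caesium phenoxide of 15 | COc1cc(C(C)C)c(Oc2c(C)c(OC)cc(C(C)C)c2[O-])cc1C.[Cs+] | intermediate (not isolated)
19 | CNP0335608.0 | COc1cc(C(C)C)c(Oc2c(C)c(OC)cc(C(C)C)c2OC2=C(C)C(=O)C=C(C(C)C)C2=O)cc1C | target

**Total step count:** 10. **Longest linear sequence:** 8 steps (steps 1–7 and 10). Steps 8 and 9 branch off from 3.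

**Steps most likely to fail**

Step 7. Push–pull donation from the β-oxygen may slow CO loss, so that thermal decay of the complex competes. It may also steer the vinylcarbene intermediate into ring closure without CO insertion. The fallback sets out from 3 and 17 and comes back at 15. It makes ring B from a thymol unit instead of building it. The caesium phenoxide of 3 displaces bromide from 17 (Cs2CO3, MeCN, 0 °C) to give 3-(4-methoxy-5-methyl-2-isopropylphenoxy)-5-isopropyl-2-methyl-1,4-benzoquinone F1. Aqueous sodium dithionite reduces this to the corresponding hydroquinone F2. One equivalent of MeI with K2CO3 in acetone should then methylate only the open hydroxyl at B3, which is flanked by CH3 and H. The B6 hydroxyl is buried between the isopropyl and aryloxy groups, so this should give 15.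

Step 6. The vinyllithium may lose lithium aryloxide by β-elimination, with release of propyne, before the sparingly soluble chromium hexacarbonyl captures it. Any E-bromide carried over from step 5 would decay this way at once and return 3 on work-up. The fallback sets out from 3 and 9 and comes back at 15, and it avoids the organolithium altogether.
- The phenoxide of 3 undergoes addition–elimination with purchased methyl (E)-3-bromo-2-methylacrylate (Cs2CO3, DMF) to give methyl (E)-3-aryloxy-2-methylacrylate F3.
- LiOH gives the acid F4, and oxalyl chloride with catalytic DMF gives the acid chloride F5.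
- Separately, 9 is reduced with potassium graphite in THF to dipotassium pentacarbonylchromate F6.
- F6 is acylated by F5 at −78 °C to give the potassium acylchromate F7.
- Methyl triflate converts F7 into the (E)-carbene complex F8.
- F8 enters the conditions of step 7 and converges on 15, because the alkene geometry is lost in the arene.

Step 10. Three processes may erode the substitution: electron transfer from the electron-rich phenoxide to the quinone, attack at the unsubstituted quinone carbon, and base-induced tautomerisation through the quinone methyl group. The fallback sets out from 17 and 15 and comes back at 19. It masks the quinone as a much weaker oxidant. Cyclopentadiene adds to the less substituted, isopropyl-bearing C=C of 17 (Diels–Alder, CH2Cl2, 0 °C) to give the endo adduct 6-bromo-7-methyl-4a-isopropyl-1,4,4a,8a-tetrahydro-1,4-methanonaphthalene-5,8-dione F9. This blocks the competing site. The phenoxide of 15 then replaces bromide on the remaining bromo-enedione (Cs2CO3, MeCN) to give the aryloxy adduct F10. Brief heating in o-dichlorobenzene at about 180 °C under an argon stream (retro-Diels–Alder) should release 19.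

**Further compounds**
F1 | step 7 | 3-(4-methoxy-5-methyl-2-isopropylphenoxy)-5-isopropyl-2-methyl-1,4-benzoquinone | COc1cc(C(C)C)c(OC2=C(C)C(=O)C=C(C(C)C)C2=O)cc1C
F2 | step 7 | 3-(4-methoxy-5-methyl-2-isopropylphenoxy)-5-isopropyl-2-methylbenzene-1,4-diol | COc1cc(C(C)C)c(Oc2c(C)c(O)cc(C(C)C)c2O)cc1C
F3 | step 6 | methyl (E)-3-(4-methoxy-5-methyl-2-isopropylphenoxy)-2-methylacrylate | COC(=O)/C(C)=C/Oc1cc(C)c(OC)cc1C(C)C
F4 | step 6 | (E)-3-(4-methoxy-5-methyl-2-isopropylphenoxy)-2-methylacrylic acid | OC(=O)/C(C)=C/Oc1cc(C)c(OC)cc1C(C)C
F5 | step 6 | (E)-3-(4-methoxy-5-methyl-2-isopropylphenoxy)-2-methylacryloyl chloride | ClC(=O)/C(C)=C/Oc1cc(C)c(OC)cc1C(C)C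
F6 | step 6 | dipotassium pentacarbonylchromate | [K+].[K+].O=C=[Cr-2](=C=O)(=C=O)(=C=O)=C=O
F7 | step 6 | potassium pentacarbonyl[(E)-3-aryloxy-2-methylacryloyl]chromate | [K+].[O-]C(/C(C)=C/Oc1cc(C)c(OC)cc1C(C)C)=[Cr](=C=O)(=C=O)(=C=O)(=C=O)=C=O
F8 | step 6 | pentacarbonyl[(2E)-1-methoxy-3-(4-methoxy-5-methyl-2-isopropylphenoxy)-2-methylprop-2-enylidene]chromium(0) | COC(/C(C)=C/Oc1cc(C)c(OC)cc1C(C)C)=[Cr](=C=O)(=C=O)(=C=O)(=C=O)=C=O
F9 | step 10 | endo-6-bromo-7-methyl-4a-isopropyl-1,4,4a,8a-tetrahydro-1,4-methanonaphthalene-5,8-dione (racemic, one enantiomer drawn) | CC1=C(Br)C(=O)[C@@]2(C(C)C)[C@H]3C=C[C@H](C3)[C@H]2C1=O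
F10 | step 10 | endo adduct F9 with bromine replaced by the aryloxy group of 15 (racemic, one enantiomer drawn) | CC1=C(Oc2c(C(C)C)cc(OC)c(C)c2Oc2cc(C)c(OC)cc2C(C)C)C(=O)[C@@]2(C(C)C)[C@H]3C=C[C@H](C3)[C@H]2C1=O
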